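(The runs come from a simulation from invented constants; scatter was added.)

A slow flask tempts one to count what is made per minute, and that temptation is what my colleague and I dispute here.

| setting | blue | teal | Saturday's | Friday's |
|---|---|---|---|---|
| substrate | 0.39 M | 0.58 M | 0.77 M | 0.77 M |
| temperature | −15 °C | −4 °C | −20 °C | 0 °C |
| remark | run made earlier | run made earlier |  |  |
| time |  |  | 2.5 min | 2.5 min |

blue run (percent of the substrate charged)

| time / min | target / % | substrate / % |
|---|---|---|
| 0.250 | 5 | 93 |
| 0.333 | 8 | 90 |
| 0.500 | 8 | 88 |
| 0.833 | 13 | 79 |
| 1.33 | 21 | 69 |
| 2.00 | 32 | 56 |
| 3.00 | 40 | 40 |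

teal run (percent of the substrate charged)

| time / s | target / % | substrate / % |
|---|---|---|
| 12.0 | 15 | 78 |
| 25.0 | 29 | 61 |
| 40.0 | 38 | 47 |
| 50.0 | 47 | 40 |
| 60.0 | 52 | 31 |
| 80.0 | 58 | 19 |

(scatter of a reading: 2 percentage points)

- the earlier runs were read with a standard deviation of 2 percentage points
- a reading or a percentage of target counts all its forms, free or not

1. which of the two there is more of at the end, Saturday's (isomer of the product / target)
2. which of the two there is more of at the end, Friday's (isomer of the product / target)
3. final target, as a percentage of the substrate charged, in Saturday's
4. final target, as a percentage of the substrate charged, in Friday's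

I work with the fraction left. The blue run's last reading has 40% of the substrate left at 3.00 min, which gives 0.305 min⁻¹: this is the decay constant, the logarithm of one over the fraction left, divided by the time. The same division at 1.33 min gives 0.279 min⁻¹, close to it although the flask then held more substrate, so I treat the decay as first-order and let the fraction left ignore the charge. The teal run's last reading gives 1.25 min⁻¹.

Taking the logarithm of the constant as straight in temperature through these two runs, I get 0.161 min⁻¹ for Saturday's and 2.08 min⁻¹ for Friday's. Over 2.5 min, the fraction left is then 66.8% in Saturday's and 0.556% in Friday's.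

The selectivity, target per substrate used, reads 66.7% in the blue run and 71.6% in the teal run. I apply the colder reading to Saturday's and the warmer to Friday's, which gives 22.1% and 71.2% of target. Target stays ahead of the remainder, which I take for the isomer of the product.

My colleague keeps these constants but counts the fraction used as constant times time. That gives 40.2% used in Saturday's, hence 26.9% of target. In Friday's the count reaches 520%, so my colleague stops at the charge and we differ little there, which leaves Saturday's as the test.

The forecast, holding that “this looks like parallel first-order paths”, gave 20% (14% to 28%) for Saturday's and 73% (64% to 81%) for Friday's, with target ahead in both, numbers near mine but not the same.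

Saturday's gives 22.1% of target against 10.5% of isomer of the product, and Friday's gives 75.6% of target, crystals counted in, against 23.4% of isomer of the product.

    target ⇌ isomer of the product (K = 0.450, k = 1.20 × 10⁻⁴ s⁻¹, Ea = 74.0 kJ mol⁻¹, ΔH = 28.0 kJ mol⁻¹)
    other conformer → isomer of the product (k = 0.0500 s⁻¹, Ea = 65.0 kJ mol⁻¹)
    substrate → target (k = 0.00180 s⁻¹, Ea = 75.0 kJ mol⁻¹)
    substrate ⇌ other conformer (K = 0.0860, k = 0.00120 s⁻¹, Ea = 65.0 kJ mol⁻¹, ΔH = −29.0 kJ mol⁻¹)
    crystals ⇌ target, rate k5*(cs5 - [target]) while solid is left; crystals form when [target] > cs5 (solubility = 0.200 M, k = 0.410 s⁻¹)
    (constants at −20 °C)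

Saturday's keeps 66.1% of its substrate, an average decay constant of 0.166 min⁻¹, where my colleague's count leaves 59.7%. My colleague's count holds early: at 1.25 min in Saturday's it says 20.1% used, and the flask has used 18.9%. Now take a flask like Friday's kept at −15 °C, the blue run's temperature, so I carry the blue constant over unchanged, still letting the fraction left ignore the charge. Over 2.5 min the fraction left is 46.6%, and the blue selectivity gives 35.6% of target. That flask holds 45.9% of substrate and 37.2% of target, all its forms counted.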